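**Plan**

1. Retrosynthesis: the hydroperoxide is traced to a (1S)-allylic alcohol (SN2 with H2O2) and the two esters to a diol. The γ-lactone is then cut at C6–O and C11–C12, which removes CO2 and rejoins C6–C11 as a cis-fused methylenecyclopropane. The ten-membered ring is cut at C1–C10, then C8–C9 and C4=C5, back to a bicyclic cyclopropane lactone made from an allenyl diazoacetate.
2. Enabling feature: the three-membered ring C6–C7–C11 with the exocyclic C11=C13 alkene and the C4=C5 alkene on C6. The strained C6–C11 bond is both proximal to the exocyclic alkene and allylic, so zerovalent nickel should open it to a σ-alkenyl/π-allyl unit that takes up CO2 at C11 and closes C6–O.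
3. Forward order: three-membered ring (step 2), chain growth at C5 and C8 (steps 4–6), ten-membered ring (step 9), γ-lactone by (3+2) cycloaddition with CO2 (step 11), then acetate, side-chain ester and hydroperoxide.
4. Stereochemistry: C6/C7 from catalyst-controlled cis cyclopropanation (C6 carried through the key step with retention); C8 from reagent-controlled allylboration; C1 from ligand-controlled ring closure followed by SN2 inversion; the side-chain carbinol from the chiral pool; C4=C5 geometry from E-selective olefination.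

Key step: step 11

Assumption: the SMILES is read literally, i.e. cis-fused 12,6-lactone (6S,7R,8S), 1R hydroperoxide, R side-chain carbinol, ring-cis C4=C5 (E by CIP because of the acetoxy group); germacrane numbering (C1–C15) is used throughout.
Assumption: the enantiomers of the chiral controllers in steps 2 and 6 are those expected by analogy to give the stated configurations (the mirror-image controller would be used otherwise), and the ligand enantiomer in step 9 is chosen to deliver the stated configuration; these controllers and (2-bromoallyl)tributylstannane are known, non-catalogue compounds treated as reagents.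
Assumption: ester 20 is taken as a catalogue compound (malic acid series, R enantiomer).

**Route**

Step 1
Reactants: 1 buta-2,3-dien-1-ol
Product: 3 buta-2,3-dien-1-yl diazoacetate, via bromoacetate 2 (not isolated)
Conditions: BrCH2COBr, NaHCO3, MeCN, 0 °C; then TsNHNHTs, DBU, THF, 0 °C
Reagents that add atoms: bromoacetyl bromide, O=C(Br)CBr; N,N'-bis(4-methylbenzenesulfonyl)hydrazine, Cc1ccc(cc1)S(=O)(=O)NNS(=O)(=O)c1ccc(C)cc1
Why: O-acylation followed by base-induced loss of two sulfinates from the N-alkylated ditosylhydrazine is the standard two-stage synthesis of diazoacetates and leaves the allene untouched.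

Step 2
Reactants: 3 buta-2,3-dien-1-yl diazoacetate
Product: 4 (1S,5R)-6-methylidene-3-oxabicyclo[3.1.0]hexan-2-one
Conditions: Rh2(5S-MEPY)4 (dirhodium tetrakis[methyl (5S)-2-oxopyrrolidine-5-carboxylate], 1 mol %), CH2Cl2, 40 °C, slow addition
Reagents that add atoms: none
Why: Intramolecular carbenoid cyclopropanation of the proximal allene C=C closes the γ-lactone and the methylenecyclopropane together; the tether enforces cis fusion and the chiral carboxamidate ligands select the alkene face, setting C6 and C7 (sense by analogy with allylic diazoacetates).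

Step 3
Reactants: 5 triethyl phosphonoacetate; 6 3-bromo-1,1-dimethoxypropane
Product: 7 ethyl 2-(diethoxyphosphoryl)-5,5-dimethoxypentanoate
Conditions: NaH, DMF, 0 → 60 °C
Reagents that add atoms: none
Why: C-alkylation of the sodium phosphonoacetate with a primary bromide installs C1–C3, with C1 masked as its dimethyl acetal.

Step 4
Reactants: 4 (1S,5R)-6-methylidene-3-oxabicyclo[3.1.0]hexan-2-one; 7 ethyl 2-(diethoxyphosphoryl)-5,5-dimethoxypentanoate
Product: 9 ethyl (2E)-2-(3,3-dimethoxypropyl)-3-[(1S,2R)-2-(hydroxymethyl)-3-methylidenecyclopropyl]prop-2-enoate, via lactol 8 (not isolated)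
Conditions: DIBAL-H (iBu2AlH), CH2Cl2, −78 °C; then sodium salt of 7 (NaH, THF), −78 → 0 °C
Reagents that add atoms: none
Why: Partial reduction to the aluminium lactolate and in situ Horner–Wadsworth–Emmons olefination of the ring-opened aldehyde should give the (E)-enoate (ester trans to C6), which fixes the ring-cis C4=C5 geometry; the cold aluminium alkoxide should not undergo oxa-Michael closure.

Step 5
Reactants: 9 hydroxy enoate
Product: 10 ethyl (2E)-2-(3,3-dimethoxypropyl)-3-[(1S,2R)-2-formyl-3-methylidenecyclopropyl]prop-2-enoate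
Conditions: DMP, pyridine, CH2Cl2, 0 °C
Reagents that add atoms: none
Why: Buffered Dess–Martin oxidation of the primary carbinol should not epimerize C7, and the fully substituted alkene terminus C4 disfavors retro-Claisen rearrangement of the cis-vinylcyclopropane carbaldehyde.

Step 6
Reactants: 10 aldehyde
Product: 11 ethyl (2E)-3-{(1S,2R)-2-[(1S)-3-bromo-1-hydroxybut-3-en-1-yl]-3-methylidenecyclopropyl}-2-(3,3-dimethoxypropyl)prop-2-enoate
Conditions: (4S,5S)-2-bromo-4,5-diphenyl-1,3-bis(4-methylbenzenesulfonyl)-1,3,2-diazaborolidine, (2-bromoallyl)tributylstannane, CH2Cl2, 0 → 23 °C; then 10, −78 °C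
Reagents that add atoms: (2-bromoallyl)tributylstannane, C=C(Br)C[Sn](CCCC)(CCCC)CCCC
Why: Reagent-controlled enantioselective allylboration: tin-to-boron exchange gives a chiral B-(2-bromoallyl)diazaborolidine that adds through a chair six-membered transition state to the Si face of the aldehyde, setting C8 (S) and installing C9–C10(Br)=C14; the enoate and acetal are inert.

Step 7
Reactants: 11 bromo hydroxy enoate
Product: 12 (2E)-2-({(1S,2R)-2-[(1S)-3-bromo-1-hydroxybut-3-en-1-yl]-3-methylidenecyclopropyl}methylidene)-5,5-dimethoxypentan-1-ol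
Conditions: DIBAL-H (iBu2AlH), CH2Cl2, −78 → −40 °C
Reagents that add atoms: none
Why: 1,2-Reduction of the conjugated ester gives the C15 allylic alcohol without touching the alkenyl bromide, the acetal or the strained alkene.

Step 8
Reactants: 12 diol acetal
Product: 14 (4E)-5-{(1S,2R)-2-[(1S)-3-bromo-1-(triethylsilyloxy)but-3-en-1-yl]-3-methylidenecyclopropyl}-4-[(triethylsilyloxy)methyl]pent-4-enal, via bis-silyl acetal 13 (not isolated)
Conditions: TESOTf, 2,4,6-collidine, CH2Cl2, −40 → 0 °C; then H2O
Reagents that add atoms: triethylsilyl trifluoromethanesulfonate, CC[Si](CC)(CC)OS(=O)(=O)C(F)(F)F; water, O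
Why: The silyl triflate–collidine pair silylates both hydroxyls and then converts the dimethyl acetal, through a collidinium intermediate, into the aldehyde on aqueous work-up; this mild acetal cleavage spares silyl ethers and the vinyl-methylenecyclopropane.

Step 9
Reactants: 14 bromo aldehyde
Product: 15 (1S,4E,6S,7R,8S)-8,15-bis(triethylsilyloxy)-12-nor-6,11-cyclogermacra-4,10(14),11(13)-trien-1-ol
Conditions: CrCl2, N-[2-(4-isopropyl-4,5-dihydro-1,3-oxazol-2-yl)-6-methylphenyl]methanesulfonamide of the handedness that gives the (1S)-alcohol, Et3N, NiCl2 (cat.), THF, 23 °C, 2 mM, slow addition of 14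
Reagents that add atoms: none
Why: Intramolecular Nozaki–Hiyama–Kishi reaction: the nickel-generated C10 alkenylchromium adds to the C1 aldehyde under high dilution, closing the ten-membered ring (cis-alkene and cis-cyclopropane act as turn elements) and giving the 2-methylidene allylic alcohol directly, with the chromium-bound sulfonamide selecting the aldehyde face for 1S.

Step 10
Reactants: 15 macrocyclic allylic alcohol
Product: 16 (1S,4E,6S,7R,8S)-1-(tert-butyldimethylsilyloxy)-8,15-bis(triethylsilyloxy)-12-nor-6,11-cyclogermacra-4,10(14),11(13)-triene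
Conditions: TBSOTf, 2,6-lutidine, CH2Cl2, −78 °C
Reagents that add atoms: tert-butyldimethylsilyl trifluoromethanesulfonate, CC(C)(C)[Si](C)(C)OS(=O)(=O)C(F)(F)F
Why: Standard silylation keeps C1 masked, with a more robust ether than those at C8 and C15, while those two positions are processed.

Step 11
Reactants: 16 macrocyclic vinyl-methylenecyclopropane
Product: 17 (1S,4E,6S,7S,8S)-1-(tert-butyldimethylsilyloxy)-8,15-bis(triethylsilyloxy)germacra-4,10(14),11(13)-trien-12,6-olide (cis-fused lactone)
Conditions: Ni(cod)2 (20 mol %), 1,3-bis(2,6-diisopropylphenyl)imidazol-2-ylidene (20 mol %), CO2 (1 atm), toluene, 40 °C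
Reagents that add atoms: carbon dioxide, O=C=O
Why: Proposed new method: zerovalent nickel bound to the exocyclic C11=C13 alkene should insert into the strained C6–C11 bond, which is both proximal to that alkene and allylic to C4=C5, giving a 2-methylidene nickelacyclobutane whose C6 terminus is held as a π-allyl (C4–C5–C6); CO2 then inserts into the Ni–C11 alkenyl bond, and C6–O reductive elimination from the six-membered oxanickelacycle releases lactone and catalyst, a formal (3+2) cycloaddition driven by release of methylenecyclopropane strain. The closest known reaction types are the palladium- and nickel-catalysed (3+2) cycloadditions of methylenecyclopropanes (with CO2 through distal opening, with acceptor alkenes through proximal opening), the nickel–carbene-catalysed ring opening of unactivated vinylcyclopropanes, and nickel–carbene-catalysed incorporation of CO2 into lactone rings by C–O reductive elimination. The only ring closed is the γ-lactone, by carboxylate-to-allyl C–O bond formation at C6 in a 5-exo sense (O–C12–C11–C7–C6), preferred over the seven-membered alternative at the fully substituted C4. C6 is the only new stereocenter: nickel enters the C6–C11 bond with retention and delivers oxygen to the same face through the C11–C7 tether, so oxygen takes the place of C11 and the cis relation of C5 and C8 on the cyclopropane becomes the cis ring fusion (6S), with C7 untouched. The step needs cleavage of C6–C11 and not C6–C7 or C7–C11 (secured by the double activation of that bond), CO2 uptake at C11 and not at the allyl termini (the allyl is held η3 in the chelate while the Ni–alkenyl σ-bond is the nucleophilic site), and retention of the ring-cis C4=C5 geometry (the ring prevents syn–anti isomerisation of the allyl); 40 °C should be below the onset of the thermal vinyl-methylenecyclopropane rearrangement.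

Step 12
Reactants: 17 tris-silyl lactone
Product: 18 (1S,4E,6S,7R,8S)-1-(tert-butyldimethylsilyloxy)-8,15-dihydroxygermacra-4,10(14),11(13)-trien-12,6-olide
Conditions: HF·pyridine, pyridine, THF, 0 °C
Reagents that add atoms: none
Why: Triethylsilyl ethers are cleaved by buffered fluoride much faster than the secondary tert-butyldimethylsilyl ether, so only C8–OH and C15–OH are freed.

Step 13
Reactants: 18 diol
Product: 19 (1S,4E,6S,7R,8S)-15-acetoxy-1-(tert-butyldimethylsilyloxy)-8-hydroxygermacra-4,10(14),11(13)-trien-12,6-olide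
Conditions: AcCl, 2,4,6-collidine, CH2Cl2, −78 °C
Reagents that add atoms: acetyl chloride, CC(Cl)=O
Why: Kinetic acylation of the unhindered primary allylic alcohol at low temperature should leave the hindered secondary C8–OH free.

Step 14
Reactants: 20 methyl 2-[(4R)-2,2-dimethyl-1,3-dioxolan-4-yl]acetate
Product: 23 methyl 2-[(4R)-2,2-dimethyl-1,3-dioxolan-4-yl]prop-2-enoate, via Mannich base 21 (not isolated), via methiodide 22 (not isolated)
Conditions: LDA (LiN(iPr)2), THF, −78 °C; CH2=NMe2 iodide, −78 → 0 °C; then MeI, MeOH, 23 °C; then DBU, CH2Cl2, 23 °C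
Reagents that add atoms: N,N-dimethylmethyleneiminium iodide, C=[N+](C)C.[I-]; iodomethane (retained only in 22), CI
Why: Mannich reaction of the ester enolate, N-methylation and E1cB elimination is the standard α-methylenation; the enolate is kept at −78 °C so that the β-oxygen of the dioxolane is not expelled, and the stereocenter, which is not α to the carbonyl, is untouched.

Step 15
Reactants: 23 acrylate methyl ester
Product: 24 2-[(4R)-2,2-dimethyl-1,3-dioxolan-4-yl]prop-2-enoic acid
Conditions: LiOH, THF/H2O, 0 °C; then 1 M HCl to pH 4, 0 °C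
Reagents that add atoms: lithium hydroxide, [Li+].[OH-]
Why: Saponification of the methyl ester; the acetonide is stable to base and to brief cold acidification.

Step 16
Reactants: 19 C8 alcohol; 24 side-chain acid
Product: 25 (1S,4E,6S,7R,8S)-15-acetoxy-1-(tert-butyldimethylsilyloxy)-8-{2-[(4R)-2,2-dimethyl-1,3-dioxolan-4-yl]prop-2-enoyloxy}germacra-4,10(14),11(13)-trien-12,6-olide
Conditions: 24, 2,4,6-trichlorobenzoyl chloride, Et3N, THF, 0 °C; then 19, DMAP, toluene, 23 °C
Reagents that add atoms: none
Why: Yamaguchi esterification through the mixed anhydride acylates the hindered secondary alcohol at oxygen, so C8 keeps its configuration; short exposure to base limits translactonization.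

Step 17
Reactants: 25 silyl ether
Product: 26 (1S,4E,6S,7R,8S)-15-acetoxy-8-{2-[(4R)-2,2-dimethyl-1,3-dioxolan-4-yl]prop-2-enoyloxy}-1-hydroxygermacra-4,10(14),11(13)-trien-12,6-olide
Conditions: HF·pyridine, pyridine, THF, 0 → 23 °C
Reagents that add atoms: none
Why: Buffered fluoride cleaves the remaining silyl ether and spares the acetonide, the esters and the α-methylene lactone.

Step 18
Reactants: 26 (1S)-allylic alcohol
Product: 28 (1R,4E,6S,7R,8S)-15-acetoxy-8-{2-[(4R)-2,2-dimethyl-1,3-dioxolan-4-yl]prop-2-enoyloxy}-1-hydroperoxygermacra-4,10(14),11(13)-trien-12,6-olide, via mesylate 27 (not isolated)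
Conditions: MsCl, Et3N, CH2Cl2, −60 °C; then anhydrous H2O2, Et2O, −78 → −20 °C
Reagents that add atoms: hydrogen peroxide, OO; methanesulfonyl chloride (retained only in 27), CS(Cl)(=O)=O
Why: The allylic mesylate is displaced by hydrogen peroxide (an α-effect nucleophile) in ether at low temperature in an SN2 reaction with inversion (1S → 1R), the known mesylate-to-hydroperoxide conversion of secondary allylic alcohols; the base-free conditions avoid nucleophilic epoxidation of the enoates.

Step 19
Reactants: 28 acetonide hydroperoxide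
Product: 29 target (CNP0307408.1)
Conditions: AcOH/H2O (4:1), 35 °C
Reagents that add atoms: none
Why: Mild acid hydrolysis of the terminal acetonide; the secondary hydroperoxide, the allylic acetate and the lactone should survive dilute acetic acid.

**Compound list**

1 | buta-2,3-dien-1-ol | C=C=CCO | starting material
2 | buta-2,3-dien-1-yl bromoacetate | C=C=CCOC(=O)CBr | intermediate
3 | buta-2,3-dien-1-yl diazoacetate | C=C=CCOC(=O)C=[N+]=[N-] | intermediate
4 | (1S,5R)-6-methylidene-3-oxabicyclo[3.1.0]hexan-2-one | C=C1[C@H]2C(=O)OC[C@@H]12 | intermediate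
5 | triethyl phosphonoacetate | CCOC(=O)CP(=O)(OCC)OCC | starting material
6 | 3-bromo-1,1-dimethoxypropane | COC(CCBr)OC | starting material
7 | ethyl 2-(diethoxyphosphoryl)-5,5-dimethoxypentanoate | CCOC(=O)C(CCC(OC)OC)P(=O)(OCC)OCC | intermediate
8 | (1S,5R)-6-methylidene-3-oxabicyclo[3.1.0]hexan-2-ol (lactol, both anomers) | C=C1[C@H]2C(O)OC[C@@H]12 | intermediate
9 | ethyl (2E)-2-(3,3-dimethoxypropyl)-3-[(1S,2R)-2-(hydroxymethyl)-3-methylidenecyclopropyl]prop-2-enoate | C=C1[C@@H](/C=C(/C(=O)OCC)CCC(OC)OC)[C@H]1CO | intermediate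
10 | ethyl (2E)-2-(3,3-dimethoxypropyl)-3-[(1S,2R)-2-formyl-3-methylidenecyclopropyl]prop-2-enoate | C=C1[C@@H](/C=C(/C(=O)OCC)CCC(OC)OC)[C@H]1C=O | intermediate
11 | ethyl (2E)-3-{(1S,2R)-2-[(1S)-3-bromo-1-hydroxybut-3-en-1-yl]-3-methylidenecyclopropyl}-2-(3,3-dimethoxypropyl)prop-2-enoate | C=C1[C@@H](/C=C(/C(=O)OCC)CCC(OC)OC)[C@H]1[C@@H](O)CC(Br)=C | intermediate
12 | (2E)-2-({(1S,2R)-2-[(1S)-3-bromo-1-hydroxybut-3-en-1-yl]-3-methylidenecyclopropyl}methylidene)-5,5-dimethoxypentan-1-ol | C=C1[C@@H](/C=C(/CO)CCC(OC)OC)[C@H]1[C@@H](O)CC(Br)=C | intermediate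
13 | bis(triethylsilyl) ether of 12 (dimethyl acetal intact) | C=C1[C@@H](/C=C(/CO[Si](CC)(CC)CC)CCC(OC)OC)[C@H]1[C@@H](O[Si](CC)(CC)CC)CC(Br)=C | intermediate
14 | (4E)-5-{(1S,2R)-2-[(1S)-3-bromo-1-(triethylsilyloxy)but-3-en-1-yl]-3-methylidenecyclopropyl}-4-[(triethylsilyloxy)methyl]pent-4-enal | C=C1[C@@H](/C=C(/CO[Si](CC)(CC)CC)CCC=O)[C@H]1[C@@H](O[Si](CC)(CC)CC)CC(Br)=C | intermediate
15 | (1S,4E,6S,7R,8S)-8,15-bis(triethylsilyloxy)-12-nor-6,11-cyclogermacra-4,10(14),11(13)-trien-1-ol (cis-fused methylenecyclopropane on the ten-membered ring) | C=C1[C@H]2/C=C(/CO[Si](CC)(CC)CC)CC[C@H](O)C(=C)C[C@H](O[Si](CC)(CC)CC)[C@@H]12 | intermediate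
16 | 1-O-tert-butyldimethylsilyl ether of 15 | C=C1[C@H]2/C=C(/CO[Si](CC)(CC)CC)CC[C@H](O[Si](C)(C)C(C)(C)C)C(=C)C[C@H](O[Si](CC)(CC)CC)[C@@H]12 | intermediate
17 | (1S,4E,6S,7S,8S)-1-(tert-butyldimethylsilyloxy)-8,15-bis(triethylsilyloxy)germacra-4,10(14),11(13)-trien-12,6-olide (cis-fused) | C=C1C(=O)O[C@H]2/C=C(/CO[Si](CC)(CC)CC)CC[C@H](O[Si](C)(C)C(C)(C)C)C(=C)C[C@H](O[Si](CC)(CC)CC)[C@@H]12 | intermediate
18 | (1S,4E,6S,7R,8S)-1-(tert-butyldimethylsilyloxy)-8,15-dihydroxygermacra-4,10(14),11(13)-trien-12,6-olide | C=C1C(=O)O[C@H]2/C=C(/CO)CC[C@H](O[Si](C)(C)C(C)(C)C)C(=C)C[C@H](O)[C@@H]12 | intermediate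
19 | (1S,4E,6S,7R,8S)-15-acetoxy-1-(tert-butyldimethylsilyloxy)-8-hydroxygermacra-4,10(14),11(13)-trien-12,6-olide | C=C1C(=O)O[C@H]2/C=C(/COC(C)=O)CC[C@H](O[Si](C)(C)C(C)(C)C)C(=C)C[C@H](O)[C@@H]12 | intermediate
20 | methyl 2-[(4R)-2,2-dimethyl-1,3-dioxolan-4-yl]acetate | COC(=O)C[C@@H]1COC(C)(C)O1 | starting material
21 | methyl 3-(dimethylamino)-2-[(4R)-2,2-dimethyl-1,3-dioxolan-4-yl]propanoate (α-epimers) | COC(=O)C(CN(C)C)[C@@H]1COC(C)(C)O1 | intermediate
22 | trimethylammonium iodide (methiodide) of 21 | COC(=O)C(C[N+](C)(C)C)[C@@H]1COC(C)(C)O1.[I-] | intermediate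
23 | methyl 2-[(4R)-2,2-dimethyl-1,3-dioxolan-4-yl]prop-2-enoate | COC(=O)C(=C)[C@@H]1COC(C)(C)O1 | intermediate
24 | 2-[(4R)-2,2-dimethyl-1,3-dioxolan-4-yl]prop-2-enoic acid | OC(=O)C(=C)[C@@H]1COC(C)(C)O1 | intermediate
25 | 8-O-{2-[(4R)-2,2-dimethyl-1,3-dioxolan-4-yl]prop-2-enoyl} derivative of 19 | C=C1C(=O)O[C@H]2/C=C(/COC(C)=O)CC[C@H](O[Si](C)(C)C(C)(C)C)C(=C)C[C@H](OC(=O)C(=C)[C@@H]3COC(C)(C)O3)[C@@H]12 | intermediate
26 | (1S)-1-hydroxy compound from 25 (C6, C7, C8 as in the target) | C=C1C(=O)O[C@H]2/C=C(/COC(C)=O)CC[C@H](O)C(=C)C[C@H](OC(=O)C(=C)[C@@H]3COC(C)(C)O3)[C@@H]12 | intermediate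
27 | (1S)-1-O-methanesulfonate of 26 | C=C1C(=O)O[C@H]2/C=C(/COC(C)=O)CC[C@H](OS(C)(=O)=O)C(=C)C[C@H](OC(=O)C(=C)[C@@H]3COC(C)(C)O3)[C@@H]12 | intermediate
28 | (1R)-1-hydroperoxide, side-chain diol as acetonide | C=C1C(=O)O[C@H]2/C=C(/COC(C)=O)CC[C@@H](OO)C(=C)C[C@H](OC(=O)C(=C)[C@@H]3COC(C)(C)O3)[C@@H]12 | intermediate
29 | (1R,4E,6S,7R,8S)-15-acetoxy-8-{2-[(1R)-1,2-dihydroxyethyl]prop-2-enoyloxy}-1-hydroperoxygermacra-4,10(14),11(13)-trien-12,6-olide | C=C1C(=O)O[C@H]2/C=C(/COC(C)=O)CC[C@@H](OO)C(=C)C[C@H](OC(=O)C(=C)[C@@H](O)CO)[C@@H]12 | target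

**Step count**

Total steps: 19. Longest linear sequence: 16 steps (1, 2, 4–13, 16–19).

**Steps most likely to fail**

1. Step 11 (Proposed new method). Processes at risk: after ring opening the alkenyl–nickel bond may not insert CO2; competing paths are C–C reductive elimination to a bicyclic methylenecyclopentene, cleavage of C6–C7 with β-silyloxy elimination, and failure of the allyl carboxylate to leave nickel (no turnover). Fallback with known chemistry, from 16 back to 17: iodine-mediated anti ring opening of the methylenecyclopropane at the allylic C6–C11 bond (I2, CH2Cl2, 0 °C) should give the alkenyl iodide/allylic iodide F1. SN2 displacement of the allylic iodide with HCO2Cs (DMF, 0 °C) gives the formate F2; this second inversion restores net retention at C6. Methanolysis (KHCO3, MeOH, 0 °C) gives the 2-iodoallyl alcohol F3, and carbonylative lactonization (Pd(PPh3)4, CO 1 atm, K2CO3, THF, 40 °C) closes the α-methylene-γ-lactone to give 17.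

2. Step 18. Processes at risk: ionization of the allylic mesylate with loss of configurational integrity at C1, or SN2′ attack at C14 giving the transposed primary hydroperoxide. Fallback from 26 back to 28: Mitsunobu reaction with 2-nitrobenzenesulfonylhydrazide (PPh3, DEAD, THF, −30 °C) gives the allylic sulfonylhydrazine F4. On warming to 23 °C this loses sulfinic acid and then dinitrogen by retro-ene 1,3-transposition, giving the (1(10)E)-alkene with C14 as a methyl group, F5. A Schenck ene reaction (O2, hν, tetraphenylporphyrin, CH2Cl2, −20 °C) then returns oxygen to C1 with the hydrogen taken from C14, giving 28; in this variant C1 is set by the exposed face of the ring alkene, not by the alcohol.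

3. Step 9. Process at risk: poor facial selectivity at C1 in the ring-closing addition, because the ten-membered transition state may override the ligand. Fallback from 14 back to 15: ring closure without the chiral ligand (CrCl2, NiCl2 cat., DMSO, 23 °C, 2 mM) gives the C1-epimer mixture F6. Dess–Martin oxidation (DMP, pyridine, CH2Cl2, 0 °C) gives the cross-conjugated 2-methylidene ketone F7, and Corey–Bakshi–Shibata reduction (B-methyl oxazaborolidine enantiomer selected for the 1S alcohol, catecholborane, toluene, −78 °C) gives 15.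

**Further compounds**

F1 | step 11 | ring-opened diiodide from 16: 11-iodo-C11=C13 alkenyl iodide with allylic iodide at C6 (C6 inverted), 1-OTBS, 8,15-bis-OTES | C=C(I)[C@H]1[C@H](I)/C=C(/CO[Si](CC)(CC)CC)CC[C@H](O[Si](C)(C)C(C)(C)C)C(=C)C[C@@H]1O[Si](CC)(CC)CC
F2 | step 11 | C6 formate of the 11-iodo alkene (C6 configured as in 17) | C=C(I)[C@H]1[C@@H](OC=O)/C=C(/CO[Si](CC)(CC)CC)CC[C@H](O[Si](C)(C)C(C)(C)C)C(=C)C[C@@H]1O[Si](CC)(CC)CC
F3 | step 11 | C6 alcohol of the 11-iodo alkene (2-iodoallyl alcohol) | C=C(I)[C@H]1[C@@H](O)/C=C(/CO[Si](CC)(CC)CC)CC[C@H](O[Si](C)(C)C(C)(C)C)C(=C)C[C@@H]1O[Si](CC)(CC)CC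
F4 | step 18 | C1 N-(2-nitrobenzenesulfonyl)hydrazine from 26 (C1 inverted) | C=C1C(=O)O[C@H]2/C=C(/COC(C)=O)CC[C@@H](N(N)S(=O)(=O)c4ccccc4[N+](=O)[O-])C(=C)C[C@H](OC(=O)C(=C)[C@@H]3COC(C)(C)O3)[C@@H]12
F5 | step 18 | (1(10)E)-germacra-1(10),4,11(13)-trien-12,6-olide with C14 methyl, 15-acetoxy, 8-acyloxy (acetonide) | C=C1C(=O)O[C@H]2/C=C(/COC(C)=O)CC/C=C(C)/C[C@H](OC(=O)C(=C)[C@@H]3COC(C)(C)O3)[C@@H]12
F6 | step 9 | C1-epimer mixture of 15 | C=C1[C@H]2/C=C(/CO[Si](CC)(CC)CC)CCC(O)C(=C)C[C@H](O[Si](CC)(CC)CC)[C@@H]12
F7 | step 9 | C1 ketone (2-methylidene ketone) from F6 | C=C1[C@H]2/C=C(/CO[Si](CC)(CC)CC)CCC(=O)C(=C)C[C@H](O[Si](CC)(CC)CC)[C@@H]12
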